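**Retrosynthetic overview**

1. Backwards: the C1=C2 olefin comes from a C2 ketone (dienyl triflate reduction); ring E from C–N closure of a 2-aminoethyl sulfone onto the quinone; the ring B lactone oxygen from Baeyer–Villiger ring expansion of a six-membered aryl enone; ring D from a Moore rearrangement; ring A from an asymmetric Robinson annulation on 6-bromo-1-methyl-2-tetralone.
2. Key disconnection: the bond from the ring C carbon para to the lactone carbonyl to the ring D carbonyl carbon that adjoins the N-bearing carbon, closed in a cyclobutenone → dienylketene → naphthoquinone cascade.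
3. Enabling feature: ring D is a para-quinone fused to ring C whose four non-aromatic carbons (C=O, C–N, C–S, C=O) are the four carbons of a squaric acid unit, with the N-bearing carbon carried as CH and the S-bearing carbon as a thioether; the ring C carbon that receives the bond is a free CH, while the rival ortho carbon is flanked by the ring B methylene.
4. Fragments: the aryl Grignard reagent from tricyclic bromide 12 and thio-semisquarate 19 (from diisopropyl squarate and Boc-cysteamine).
5. Ring order: C and carbocyclic B (purchased tetralone) → A → D (key) → B (ring expansion) → E; the quaternary stereocentre is set in step 2.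

Key step: step 8

Remark (assumption): the sense of induction in step 2 is taken from the usual facial model for 1-phenylethylamine imines; the CIP label of the quaternary carbon changes along the route (S in 8–10 and 28–35, R in 11, 12 and 20–27) although the centre is never touched; phenanthrene numbering (C1–C10a) is used for the A–B–C part, and compounds 12 and 20–31 are mixtures of C1 epimers.

**Route**

Step 1
Reactants: 1 6-bromo-3,4-dihydronaphthalen-2(1H)-one
Product: 4 rac-6-bromo-1-methyl-3,4-dihydronaphthalen-2(1H)-one, via enamine 2 (not isolated), via iminium iodide 3 (not isolated)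
Conditions: pyrrolidine, PhH, reflux (Dean–Stark); MeI, dioxane, reflux; then H2O, AcOH, 25 °C
Reagents that add atoms: iodomethane CI; pyrrolidine C1CCNC1 (carried in 2 and 3 only); water O
Why: Stork enamine alkylation, in which the aryl-conjugated enamine of the 2-tetralone forms toward C1 and should be mono-C-methylated there before hydrolysis; the new centre is racemic and is erased in step 2.

Step 2
Reactants: 4 rac-6-bromo-1-methyl-3,4-dihydronaphthalen-2(1H)-one; 5 (S)-1-phenylethylamine; 6 pent-1-en-3-one
Product: 9 (S)-6-bromo-1-methyl-1-(3-oxopentyl)-3,4-dihydronaphthalen-2(1H)-one, via secondary enamine 7 (not isolated), via Michael adduct imine 8 (not isolated)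
Conditions: 5, TsOH (cat.), PhMe, reflux (Dean–Stark); 6, THF, 25 °C; then 10% aq AcOH, 25 °C
Reagents that add atoms: water O
Why: d'Angelo deracemising Michael addition, in which the more substituted secondary enamine should add to the enone through a compact aza-ene-like transition state on the face anti to the phenyl group of the auxiliary, which sets the quaternary centre as S.

Step 3
Reactants: 9 (S)-6-bromo-1-methyl-1-(3-oxopentyl)-3,4-dihydronaphthalen-2(1H)-one
Product: 11 (R)-7-bromo-1,4a-dimethyl-4,4a,9,10-tetrahydrophenanthren-2(3H)-one, via ketol 10 (not isolated)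
Conditions: NaOMe, MeOH, 60 °C
Reagents that add atoms: none
Why: Robinson annulation second stage (intramolecular aldol condensation of the ethyl ketone onto the tetralone carbonyl, then dehydration) should close ring A without touching the quaternary centre.

Step 4
Reactants: 11 (R)-7-bromo-1,4a-dimethyl-4,4a,9,10-tetrahydrophenanthren-2(3H)-one
Product: 12 (4a'R)-7'-bromo-1',4a'-dimethyl-3',4',4a',9'-tetrahydro-1'H-spiro[1,3-dioxolane-2,2'-phenanthrene]
Conditions: HOCH2CH2OH, TsOH (cat.), PhH, reflux (Dean–Stark)
Reagents that add atoms: ethane-1,2-diol OCCO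
Why: Ketalisation of a conjugated enone with the usual migration of the double bond to the β,γ position (C10a=C10), which masks the ketone for the Grignard step and makes C9 allylic as well as benzylic; C1 becomes a stereocentre of no consequence.

Step 5
Reactants: 13 3,4-diisopropoxycyclobut-3-ene-1,2-dione
Product: 16 3-hydroxycyclobut-3-ene-1,2-dione, via hydroxycyclobutenone 14 (not isolated), via isopropyl semisquarate 15 (not isolated)
Conditions: LiAlH(Ot-Bu)3, THF, −78 → 0 °C; then 6 M HCl, 25 → 50 °C
Reagents that add atoms: water O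
Why: Selective 1,2-hydride reduction of one squarate carbonyl, acid-induced loss of isopropanol to the semisquarate ester and hydrolysis of that vinylogous ester, the established reduction–hydrolysis route from squarates to semisquaric acid.

Step 6
Reactants: 16 3-hydroxycyclobut-3-ene-1,2-dione; 17 tert-butyl N-(2-sulfanylethyl)carbamate
Product: 19 tert-butyl N-{2-[(3,4-dioxocyclobut-1-en-1-yl)sulfanyl]ethyl}carbamate, via semisquaric chloride 18 (not isolated)
Conditions: (COCl)2, DMF (cat.), CH2Cl2, 0 → 25 °C; then 17, 2,6-lutidine, CH2Cl2, −78 → 0 °C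
Reagents that add atoms: oxalyl chloride ClC(=O)C(=O)Cl (chlorine, carried in 18 only)
Why: Vilsmeier-type conversion of the vinylogous acid into its chloride followed by addition–elimination of the thiol (vinylogous thioester formation), the thiol being far more nucleophilic than the carbamate N–H.

Step 7
Reactants: 12 (4a'R)-7'-bromo-1',4a'-dimethyl-3',4',4a',9'-tetrahydro-1'H-spiro[1,3-dioxolane-2,2'-phenanthrene]; 19 tert-butyl N-{2-[(3,4-dioxocyclobut-1-en-1-yl)sulfanyl]ethyl}carbamate
Product: 21 4-aryl-4-hydroxy-3-{[2-(tert-butoxycarbonylamino)ethyl]sulfanyl}cyclobut-2-en-1-one (aryl = C7' of ketal 12; both carbinol epimers), via arylmagnesium bromide 20 (not isolated)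
Conditions: Mg (activated with 1,2-dibromoethane), THF, 50 °C; then added to 19 (1.3 equiv), THF, −78 °C; aq NH4Cl
Reagents that add atoms: magnesium [Mg] (carried in 20 only)
Why: Grignard 1,2-addition to a cyclobutenedione, which should take the ketone-like carbonyl next to the sulfur-bearing carbon (the other carbonyl is a vinylogous thioester) and at −78 °C should outrun deprotonation of the carbamate; the carbinol configuration is uncontrolled and irrelevant.

Step 8
Reactants: 21 4-aryl-4-hydroxy-3-{[2-(tert-butoxycarbonylamino)ethyl]sulfanyl}cyclobut-2-en-1-one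
Product: 24 thioquinone (rings A–D; ring D 1,4-quinone with the [2-(Boc-amino)ethyl]sulfanyl group on the carbon next to the carbonyl attached at C7 and CH next to the carbonyl attached at C6; C2 ethylene ketal, C10a=C10 olefin, 4aR), via dienylketene 22 (not isolated), via hydroquinone 23 (not isolated)
Conditions: PhMe, 110 °C; then Ag2O, MgSO4, 25 °C
Reagents that add atoms: none
Why: Heating should open the 4-aryl-4-hydroxycyclobutenone by conrotatory four-electron ring opening with the hydroxyl rotating outward, so that the aryl group lies cis to the ketene in dienylketene 22, whose ketene carbon then closes onto the ortho aromatic carbon; tautomerisation gives naphthalenediol 23 and Ag2O oxidises it to quinone 24. The closest known reaction type is the Moore rearrangement of squarate-derived 4-aryl-4-hydroxycyclobutenones to 1,4-naphthoquinones. Ring D is the only ring closed, by a thermal six-electron electrocyclisation onto ring C followed by rearomatisation. No stereocentre is formed: the carbinol centre of 21 is destroyed and the quaternary carbon is remote. The step needs site selectivity between the two ortho carbons of ring C, which the peri ring B methylene beside the inner carbon should secure in favour of the free CH para to the future lactone carbonyl. The placement of S and H in ring D follows from the connectivity of 21, in which the S-bearing carbon is bonded to the carbinol carbon and the CH carbon to the carbonyl carbon that becomes the ketene.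

Step 9
Reactants: 24 thioquinone
Product: 26 sulfonylquinone (as 24 with S oxidised to SO2), via sulfoxide 25 (not isolated)
Conditions: (NH4)6Mo7O24·4H2O (cat.), 30% aq H2O2, THF/t-BuOH, 0 → 25 °C
Reagents that add atoms: hydrogen peroxide OO
Why: Peroxide oxidation of a sulfide to the sulfone catalysed by (NH4)6Mo7O24, chosen because the peroxo complex of this catalyst should oxidise sulfur much faster than it epoxidises the isolated trisubstituted olefin.

Step 10
Reactants: 26 sulfonylquinone
Product: 27 enone (as 26 with C9 oxidised to C=O, conjugated with C10=C10a and ring C)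
Conditions: CrO3, 3,5-dimethylpyrazole, CH2Cl2, −20 °C
Reagents that add atoms: chromium trioxide O=[Cr](=O)=O
Why: Allylic oxidation with the CrO3–3,5-dimethylpyrazole complex, as in the oxidation of homoallylic-ketal olefins to enones, should take the only methylene that is both allylic and benzylic (C9).

Step 11
Reactants: 27 enone
Product: 28 enol lactone (ring B now the seven-membered Ar–C(=O)–O–CH=C10a lactone; C2 ketal, sulfonylquinone and NHBoc unchanged; 4aS)
Conditions: mCPBA, Na2HPO4, CH2Cl2, 0 → 25 °C
Reagents that add atoms: 3-chloroperbenzoic acid OOC(=O)c1cccc(Cl)c1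
Why: Baeyer–Villiger oxidation of an aryl alkenyl ketone, in which the β,β-disubstituted alkenyl carbon should migrate in preference to the strongly electron-poor quinone-fused aryl group and so insert oxygen between C9 and C10 to give the enol ester.

Step 12
Reactants: 28 enol lactone
Product: 31 keto thiazine-quinone (rings A–E; C2 ketone, C1–H, enol lactone; 4aS), via ammonium trifluoroacetate 29 (not isolated), via aminohydroquinone 30 (not isolated)
Conditions: CF3CO2H/CH2Cl2/H2O, 0 → 25 °C; then aq NaHCO3, MeCN, air, 25 °C
Reagents that add atoms: water O; trifluoroacetic acid OC(=O)C(F)(F)F (counter-ion of 29 only)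
Why: Acidolysis (Boc cleavage, ketal hydrolysis) and neutralisation should free the amine, which adds to the sulfone-activated quinone CH carbon (six-membered aza-Michael closure) and is re-oxidised by air, the way 2-aminoethanesulfonyl quinones close to thiazine dioxides; should the ketone conjugate into ring A, that isomer converges in step 13.

Step 13
Reactants: 31 keto thiazine-quinone
Product: 32 dienyl triflate (C2–OTf, C1=C2 and C10a=C10 in conjugation with the lactone oxygen)
Conditions: Tf2O, 2,6-di-tert-butyl-4-methylpyridine, CH2Cl2, 0 → 25 °C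
Reagents that add atoms: trifluoromethanesulfonic anhydride O=S(=O)(OS(=O)(=O)C(F)(F)F)C(F)(F)F
Why: Thermodynamic enol triflate formation with triflic anhydride and a hindered pyridine should remove the doubly activated C1–H and give the conjugated dienyl triflate, while the vinylogous amide N–H of ring E is too electron-poor to compete.

Step 14
Reactants: 32 dienyl triflate
Product: 35 target CNP0348176.1, via hydroquinone triflate 33 (not isolated), via hydroquinone 34 (not isolated)
Conditions: Pd(OAc)2, PPh3, Bu3N, HCO2H, DMF, 60 °C; then air, 25 °C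
Reagents that add atoms: none
Why: Formate reduction of an enol triflate catalysed by Pd(OAc)2/PPh3 (oxidative addition to zerovalent palladium, formate exchange, decarboxylation, reductive elimination) should replace OTf by H with the diene in place; the quinone is expected to pass through its hydroquinone and to be re-oxidised by air.

**Compound list**

1 | 6-bromo-3,4-dihydronaphthalen-2(1H)-one | O=C1CCc2cc(Br)ccc2C1 | starting material
2 | 1-(6-bromo-3,4-dihydronaphthalen-2-yl)pyrrolidine | Brc1ccc2C=C(N3CCCC3)CCc2c1 | intermediate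
3 | 1-(6-bromo-1-methyl-3,4-dihydronaphthalen-2(1H)-ylidene)pyrrolidinium iodide | CC1c2ccc(Br)cc2CCC1=[N+]1CCCC1.[I-] | intermediate
4 | rac-6-bromo-1-methyl-3,4-dihydronaphthalen-2(1H)-one | CC1C(=O)CCc2cc(Br)ccc12 | intermediate
5 | (S)-1-phenylethylamine | C[C@H](N)c1ccccc1 | starting material
6 | pent-1-en-3-one | CCC(=O)C=C | starting material
7 | 6-bromo-1-methyl-N-[(1S)-1-phenylethyl]-3,4-dihydronaphthalen-2-amine (secondary enamine, in equilibrium with its imine) | C[C@H](NC1=C(C)c2ccc(Br)cc2CC1)c1ccccc1 | intermediate
8 | (1S)-6-bromo-1-methyl-1-(3-oxopentyl)-N-[(1S)-1-phenylethyl]-3,4-dihydronaphthalen-2(1H)-imine | CCC(=O)CC[C@]2(C)C(=N[C@@H](C)c3ccccc3)CCc1cc(Br)ccc12 | intermediate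
9 | (S)-6-bromo-1-methyl-1-(3-oxopentyl)-3,4-dihydronaphthalen-2(1H)-one | CCC(=O)CC[C@]2(C)C(=O)CCc1cc(Br)ccc12 | intermediate
10 | (4aS)-7-bromo-10a-hydroxy-1,4a-dimethyl-3,4,4a,9,10,10a-hexahydrophenanthren-2(1H)-one (C1 and C10a unassigned) | O=C1CC[C@]2(C)C(O)(C1C)CCc1cc(Br)ccc12 | intermediate
11 | (R)-7-bromo-1,4a-dimethyl-4,4a,9,10-tetrahydrophenanthren-2(3H)-one | O=C1CC[C@]2(C)C(=C1C)CCc1cc(Br)ccc12 | intermediate
12 | (4a'R)-7'-bromo-1',4a'-dimethyl-3',4',4a',9'-tetrahydro-1'H-spiro[1,3-dioxolane-2,2'-phenanthrene] (C1' epimers) | CC1C3(OCCO3)CC[C@]2(C)C1=CCc1cc(Br)ccc12 | intermediate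
13 | 3,4-diisopropoxycyclobut-3-ene-1,2-dione (diisopropyl squarate) | CC(C)OC1=C(OC(C)C)C(=O)C1=O | starting material
14 | 4-hydroxy-2,3-diisopropoxycyclobut-2-en-1-one | CC(C)OC1=C(OC(C)C)C(O)C1=O | intermediate
15 | 3-isopropoxycyclobut-3-ene-1,2-dione | CC(C)OC1=CC(=O)C1=O | intermediate
16 | 3-hydroxycyclobut-3-ene-1,2-dione (semisquaric acid) | OC1=CC(=O)C1=O | intermediate
17 | tert-butyl N-(2-sulfanylethyl)carbamate | CC(C)(C)OC(=O)NCCS | starting material
18 | 3-chlorocyclobut-3-ene-1,2-dione | ClC1=CC(=O)C1=O | intermediate
19 | tert-butyl N-{2-[(3,4-dioxocyclobut-1-en-1-yl)sulfanyl]ethyl}carbamate | CC(C)(C)OC(=O)NCCSC1=CC(=O)C1=O | intermediate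
20 | arylmagnesium bromide of 12 (MgBr at C7') | CC1C3(OCCO3)CC[C@]2(C)C1=CCc1cc([Mg]Br)ccc12 | intermediate
21 | 4-aryl-4-hydroxy-3-{[2-(tert-butoxycarbonylamino)ethyl]sulfanyl}cyclobut-2-en-1-one, aryl = C7' of ketal 12 (carbinol epimers) | CC1C3(OCCO3)CC[C@]2(C)C1=CCc1cc(C4(O)C(SCCNC(=O)OC(C)(C)C)=CC4=O)ccc12 | intermediate
22 | 4-aryl-4-hydroxy-3-{[2-(Boc-amino)ethyl]sulfanyl}buta-1,3-dien-1-one (dienylketene) | CC1C3(OCCO3)CC[C@]2(C)C1=CCc1cc(C(O)=C(SCCNC(=O)OC(C)(C)C)C=C=O)ccc12 | intermediate
23 | ring D 1,4-naphthalenediol with the thioether next to the hydroxyl carbon attached at C7 | CC1C3(OCCO3)CC[C@]2(C)C1=CCc1cc4c(O)c(SCCNC(=O)OC(C)(C)C)cc(O)c4cc12 | intermediate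
24 | thioquinone (ring D quinone, thioether next to the carbonyl attached at C7; C2 ketal; C10a=C10) | CC1C3(OCCO3)CC[C@]2(C)C1=CCc1cc4c(cc12)C(=O)C=C(SCCNC(=O)OC(C)(C)C)C4=O | intermediate
25 | sulfoxide of 24 | CC1C3(OCCO3)CC[C@]2(C)C1=CCc1cc4c(cc12)C(=O)C=C(S(=O)CCNC(=O)OC(C)(C)C)C4=O | intermediate
26 | sulfonylquinone (sulfone of 24) | CC1C3(OCCO3)CC[C@]2(C)C1=CCc1cc4c(cc12)C(=O)C=C(S(=O)(=O)CCNC(=O)OC(C)(C)C)C4=O | intermediate
27 | 9-oxo enone of 26 | CC1C3(OCCO3)CC[C@]2(C)C1=CC(=O)c1cc4c(cc12)C(=O)C=C(S(=O)(=O)CCNC(=O)OC(C)(C)C)C4=O | intermediate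
28 | seven-membered enol lactone (ring B), C2 ketal, sulfonylquinone, NHBoc | CC1C3(OCCO3)CC[C@]2(C)C1=COC(=O)c1cc4c(cc12)C(=O)C=C(S(=O)(=O)CCNC(=O)OC(C)(C)C)C4=O | intermediate
29 | ammonium trifluoroacetate of the deprotected amino ketone | CC1C(=O)CC[C@]2(C)C1=COC(=O)c1cc4c(cc12)C(=O)C=C(S(=O)(=O)CC[NH3+])C4=O.[O-]C(=O)C(F)(F)F | intermediate
30 | ring E closed, ring D as aminohydroquinone | CC1C(=O)CC[C@]2(C)C1=COC(=O)c1cc4c(O)c5c(NCCS5(=O)=O)c(O)c4cc12 | intermediate
31 | keto thiazine-quinone (rings A–E, C2 ketone, C1–H) | CC1C(=O)CC[C@]2(C)C1=COC(=O)c1cc4c(cc12)C(=O)C1=C(C4=O)S(=O)(=O)CCN1 | intermediate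
32 | dienyl triflate of 31 (C2–OTf) | CC1=C(OS(=O)(=O)C(F)(F)F)CC[C@]2(C)C1=COC(=O)c1cc4c(cc12)C(=O)C1=C(C4=O)S(=O)(=O)CCN1 | intermediate
33 | hydroquinone form of 32 | CC1=C(OS(=O)(=O)C(F)(F)F)CC[C@]2(C)C1=COC(=O)c1cc4c(O)c5c(NCCS5(=O)=O)c(O)c4cc12 | intermediate
34 | hydroquinone form of the target | CC1=CCC[C@]2(C)C1=COC(=O)c1cc4c(O)c5c(NCCS5(=O)=O)c(O)c4cc12 | intermediate
35 | CNP0348176.1 (S at the quaternary carbon) | CC1=CCC[C@]2(C)C1=COC(=O)c1cc3c(cc12)C(=O)C1=C(C3=O)S(=O)(=O)CCN1 | target

**Count and risks**

Total step count: 14. Longest linear sequence: 12 steps (1–4, then 7–14); steps 5 and 6 form the two-step side branch.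

Steps most likely to fail:

1. Step 11 (Baeyer–Villiger ring expansion). The conjugated, electron-poor aryl ketone may resist peracid addition or alkenyl migration, and the enol lactone double bond may be over-oxidised once formed. The fallback cleaves and re-closes instead of rearranging; it sets out from 27 and returns at 28. 1,4-Hydrosilylation catalysed by RhCl(PPh3)3 (Et3SiH, PhH, 60 °C) should reduce the enone to the triethylsilyl enol ether of the saturated 9-ketone and at the same time mask the quinone as its bis(triethylsilyl) hydroquinone ether, the tris(triethylsilyl) compound F1. Ozonolysis of the enol ether double bond (O3, CH2Cl2/MeOH, −78 °C; Me2S), then desilylation and re-oxidation (Bu4NF/AcOH; Ag2O), should give the aldehyde acid F2, with C9 as CO2H on ring C and C10 as CHO on C10a. Enol lactonisation (2,4,6-trichlorobenzoyl chloride, Et3N, DMAP, PhMe) then closes ring B to 28.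

2. Step 14 (triflate reduction beside a quinone). The quinone may sequester or re-oxidise zerovalent palladium so that the reduction stalls, or the amine/formate medium may erode the enol lactone during a slow reaction. The fallback masks the quinone first; it sets out from 32 and returns at 35. Reduction (Na2S2O4, EtOAc/H2O) and silylation (TBSOTf, 2,6-lutidine, CH2Cl2) should give the bis(tert-butyldimethylsilyl) hydroquinone triflate F3. The same Pd(OAc)2/PPh3/formate reduction then gives the bis(tert-butyldimethylsilyl) hydroquinone diene F4. Desilylation (HF·pyridine, THF) and oxidation (Ag2O) give 35.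

3. Step 12 (global acidolysis and ring E closure). The enol lactone may hydrolyse or the double bond may migrate uncontrollably in aqueous acid, and the free amine may attack the lactone. The fallback closes ring E before the ring expansion and removes the ketal last under mild conditions; it sets out from 27 and returns at 31. Non-aqueous Boc cleavage that spares the ketal (TMSOTf, 2,6-lutidine, CH2Cl2, 0 °C; MeOH), then aq NaHCO3 and air, should give the thiazine-quinone enone ketal F5. Baeyer–Villiger oxidation (mCPBA, Na2HPO4, CH2Cl2) gives the thiazine-quinone enol lactone ketal F6. Mild transketalisation (PPTS, acetone/H2O, 25 °C) gives 31.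

**Further compounds**

F1 | step 11 | tris(triethylsilyl) compound: 9-triethylsilyloxy C9=C10 enol ether, C10a–H, ring D as bis(triethylsilyl) ether of the sulfonyl hydroquinone, C2 ketal, NHBoc | CC1C3(OCCO3)CC[C@]2(C)C1C=C(O[Si](CC)(CC)CC)c1cc4c(O[Si](CC)(CC)CC)c(S(=O)(=O)CCNC(=O)OC(C)(C)C)cc(O[Si](CC)(CC)CC)c4cc12
F2 | step 11 | aldehyde acid: ring C carboxylic acid ortho to the quaternary carbon, formyl group on C10a, C2 ketal, sulfonylquinone, NHBoc | CC1C3(OCCO3)CC[C@](C)(C1C=O)c1cc2c(cc1C(=O)O)C(=O)C(S(=O)(=O)CCNC(=O)OC(C)(C)C)=CC2=O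
F3 | step 14 | bis(tert-butyldimethylsilyl) hydroquinone ether of dienyl triflate 32 | CC1=C(OS(=O)(=O)C(F)(F)F)CC[C@]2(C)C1=COC(=O)c1cc4c(O[Si](C)(C)C(C)(C)C)c5c(NCCS5(=O)=O)c(O[Si](C)(C)C(C)(C)C)c4cc12
F4 | step 14 | bis(tert-butyldimethylsilyl) hydroquinone ether of the target | CC1=CCC[C@]2(C)C1=COC(=O)c1cc4c(O[Si](C)(C)C(C)(C)C)c5c(NCCS5(=O)=O)c(O[Si](C)(C)C(C)(C)C)c4cc12
F5 | step 12 | thiazine-quinone enone ketal (rings C–E complete, C9 ketone, C10=C10a, C2 ketal) | CC1C3(OCCO3)CC[C@]2(C)C1=CC(=O)c1cc4c(cc12)C(=O)C1=C(C4=O)S(=O)(=O)CCN1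
F6 | step 12 | thiazine-quinone enol lactone ketal (ring B lactone, C2 ketal) | CC1C3(OCCO3)CC[C@]2(C)C1=COC(=O)c1cc4c(cc12)C(=O)C1=C(C4=O)S(=O)(=O)CCN1
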